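The target is (2S)-hesperetin with prenyl groups at C6, C8 and C5'. The route rests on cutting the C1''–C2'' bond of both ring A prenyl groups: C6 lies between the 5-OH and the 7-OH, and C8 sits next to the 7-OH (its other neighbour, C8a, carries the ether oxygen O1), so each benzylic CH2 can be the exocyclic carbon of an ortho-quinone methide. In one operation the key step expels dimethylamine from both arms of a 6,8-bis(dimethylaminomethyl)flavanone and moves a 2-methylprop-1-enyl group from boron onto each CH2. Its precursor is unprotected (2S)-hesperetin after twofold Mannich aminomethylation; ring B is prenylated afterwards through C–H borylation.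

Key step: step 2

Remark: (2S)-hesperetin is taken as bought enantiopure; C8 has only one phenolic neighbour (O7), so its quinone methide must be the 7-oxo form, and the order in which the two arms react in step 2 is unknown and immaterial (C8 is drawn first only to give intermediates 6–8 defined structures).

**Route**

Step 1
Reactants: 1 (2S)-hesperetin; 2 formaldehyde; 3 dimethylamine
Product: 4 (2S)-6,8-bis[(dimethylamino)methyl]hesperetin
Conditions: 37% aq. CH2O (2.3 equiv), 40% aq. Me2NH (2.3 equiv), i-PrOH, 0 °C to rt
Reagents that add atoms: formaldehyde (second equivalent), C=O; dimethylamine (second equivalent), CNC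
Why: Twofold phenolic Mannich reaction in which two iminium ions, each made from one molecule of 2 and one of 3, attack C6 and C8, the only unsubstituted and by far the most nucleophilic positions (ring A is phloroglucinol-type, ring B guaiacol-type and unreactive at room temperature), while C2 is not touched because the amine only deprotonates the 7-OH, whose phenoxide lowers the acidity of C3–H.

Step 2
Reactants: 4 (2S)-6,8-bis[(dimethylamino)methyl]hesperetin; 5 2-methylprop-1-enylboronic acid
Product: 9 (2S)-6,8-diprenylhesperetin, via C8 quinone methide 6 (not isolated), via 8-prenyl mono-Mannich base 7 (not isolated), via C6 quinone methide 8 (not isolated)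
Conditions: 5 (5 equiv), toluene/1,4-dioxane (3:1), 95 °C, slow Ar stream; then aq. NH4Cl
Reagents that add atoms: 2-methylprop-1-enylboronic acid (second equivalent), CC(C)=CB(O)O
Why: Each aminomethyl arm sits ortho to a free phenol (O7 for the C8 arm, O7 or O5 for the C6 arm); the boronic acid esterifies that phenol, coordination of nitrogen to boron makes dimethylamine a leaving group, and heating expels it to give the ortho-quinone methide (6, and 8 after the first transfer). In the O-bound boron ate complex the alkenyl group migrates from boron to the exocyclic methylene carbon within a six-membered cyclic array, which rearomatises ring A and, after hydrolysis, returns the phenol. The closest known reaction type is the Petasis-type 1,4-addition of alkenylboronic acids to ortho-quinone methides released thermally from phenolic Mannich bases, here run twice on one ring with one molecule of 5 consumed per arm. No ring is closed and no stereocentre is created; the existing C2 centre is a bystander. Because the carbon that leaves boron ends up as C2'' with its double bond in place, a reverse-prenyl isomer cannot form. The step needs the quinone methide to be captured faster than it oligomerises, re-adds amine or alkylates a second flavanone, and it needs C2 to survive: intramolecular delivery from boron, the excess of 5, the escape of volatile dimethylamine in the argon stream and the near-neutral medium provide this, and the 3'-OH of ring B, having no aminomethyl neighbour, stays passive.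

Step 3
Reactants: 9 (2S)-6,8-diprenylhesperetin
Product: 10 (2S)-6,8-diprenyl-7,3'-bis-O-(triisopropylsilyl)hesperetin
Conditions: TIPSCl (3 equiv), imidazole (6 equiv), DMAP (0.1 equiv), DMF, 40 °C
Reagents that add atoms: chlorotriisopropylsilane, CC(C)[Si](Cl)(C(C)C)C(C)C; chlorotriisopropylsilane (second equivalent), CC(C)[Si](Cl)(C(C)C)C(C)C
Why: Standard silyl ether formation in which the acidic 7-OH and the 3'-OH each take up one silyl group while the 5-OH, hydrogen-bonded to the C4 carbonyl and flanked by the C6 prenyl group, stays free, and imidazole is too weak a base to open the pyranone ring.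

Step 4
Reactants: 10 (2S)-6,8-diprenyl-7,3'-bis-O-(triisopropylsilyl)hesperetin
Product: 13 5'-(pinacolatoboryl) derivative of 10, via 5-O-boryl ester 11 (not isolated), via 5-O-boryl 5'-boronate 12 (not isolated)
Conditions: HBpin (1.1 equiv), THF, rt to 40 °C; then B2pin2 (1.5 equiv), [Ir(OMe)(cod)]2 (3 mol %), 4,4'-di-tert-butyl-2,2'-bipyridine (6 mol %), THF, 70 °C; aq. NH4Cl work-up
Reagents that add atoms: bis(pinacolato)diboron, CC1(C)OB(OC1(C)C)B1OC(C)(C)C(C)(C)O1
Why: Iridium-catalysed aromatic C–H borylation under steric control, in which ring A has no C–H, C2' lies between two substituents, and of the two remaining ring B positions C5' is next to the small OMe group and is the more acidic C–H whereas C6' is next to the branched C2 carbon, so the boryl group should enter at C5'; the 5-OH is masked in the flask as its O–Bpin ester (cleaved on work-up) so that it cannot chelate iridium, and trisubstituted alkenes are poor substrates for hydroboration under these conditions.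

Step 5
Reactants: 13 5'-(pinacolatoboryl) derivative of 10; 14 prenyl bromide
Product: 15 7,3'-bis-O-(triisopropylsilyl)isoamoritin
Conditions: 14 (2 equiv), Pd(PPh3)4 (5 mol %), K3PO4 (3 equiv), THF/H2O (10:1), 40 °C
Reagents that add atoms: none
Why: Suzuki–Miyaura allyl–aryl coupling in which zerovalent palladium ionises 14 to an η3-prenyl complex, the aryl group transmetalates from the phosphate-activated boronate and reductive elimination at the unsubstituted CH2 terminus gives the linear prenyl arene, while the silyl ethers and the chelated, poorly nucleophilic 5-OH keep the phenols from being O-prenylated and the mild base at 40 °C is chosen to spare C2.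

Step 6
Reactants: 15 7,3'-bis-O-(triisopropylsilyl)isoamoritin
Product: 16 isoamoritin
Conditions: TBAF (3 equiv), AcOH (3 equiv), THF, 0 °C to rt
Reagents that add atoms: none
Why: Fluoride-induced cleavage of the two aryl silyl ethers, buffered with acetic acid so that no phenoxide or enolate builds up that could open the pyranone ring at C2, and without any strong acid that could cyclise a prenyl group onto a neighbouring phenol.

**Compound list**

1 | (2S)-hesperetin, (2S)-5,7-dihydroxy-2-(3-hydroxy-4-methoxyphenyl)chroman-4-one | COc1ccc([C@@H]2CC(=O)c3c(O)cc(O)cc3O2)cc1O | starting material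
2 | formaldehyde | C=O | starting material
3 | dimethylamine | CNC | starting material
4 | (2S)-6,8-bis[(dimethylamino)methyl]hesperetin | COc1ccc([C@@H]2CC(=O)c3c(O)c(CN(C)C)c(O)c(CN(C)C)c3O2)cc1O | intermediate
5 | 2-methylprop-1-enylboronic acid | CC(C)=CB(O)O | starting material
6 | C8 quinone methide (in flask): 7-oxo-8-methylidene form of 4 after loss of the C8 amine, with C6 still carrying CH2NMe2 | COc1ccc([C@@H]2CC(=O)C3=C(O2)C(=C)C(=O)C(CN(C)C)=C3O)cc1O | intermediate
7 | (2S)-6-[(dimethylamino)methyl]-8-(3-methylbut-2-enyl)hesperetin (in flask) | COc1ccc([C@@H]2CC(=O)c3c(O)c(CN(C)C)c(O)c(CC=C(C)C)c3O2)cc1O | intermediate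
8 | C6 quinone methide (in flask): 7-oxo-6-methylidene form of 7 after loss of the C6 amine, with C8 prenylated | COc1ccc([C@@H]2CC(=O)C3=C(O)C(=C)C(=O)C(CC=C(C)C)=C3O2)cc1O | intermediate
9 | (2S)-6,8-diprenylhesperetin, (2S)-5,7-dihydroxy-2-(3-hydroxy-4-methoxyphenyl)-6,8-bis(3-methylbut-2-enyl)chroman-4-one | COc1ccc([C@@H]2CC(=O)c3c(O)c(CC=C(C)C)c(O)c(CC=C(C)C)c3O2)cc1O | intermediate
10 | (2S)-6,8-diprenyl-7,3'-bis-O-(triisopropylsilyl)hesperetin (5-OH free) | COc1ccc([C@@H]2CC(=O)c3c(O)c(CC=C(C)C)c(O[Si](C(C)C)(C(C)C)C(C)C)c(CC=C(C)C)c3O2)cc1O[Si](C(C)C)(C(C)C)C(C)C | intermediate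
11 | 5-O-(pinacolatoboryl) ester of 10 (in flask) | COc1ccc([C@@H]2CC(=O)c3c(OB4OC(C)(C)C(C)(C)O4)c(CC=C(C)C)c(O[Si](C(C)C)(C(C)C)C(C)C)c(CC=C(C)C)c3O2)cc1O[Si](C(C)C)(C(C)C)C(C)C | intermediate
12 | 5-O-(pinacolatoboryl)-5'-(pinacolatoboryl) derivative of 10 (in flask) | COc1c(O[Si](C(C)C)(C(C)C)C(C)C)cc([C@@H]2CC(=O)c3c(OB4OC(C)(C)C(C)(C)O4)c(CC=C(C)C)c(O[Si](C(C)C)(C(C)C)C(C)C)c(CC=C(C)C)c3O2)cc1B1OC(C)(C)C(C)(C)O1 | intermediate
13 | 5'-(pinacolatoboryl) derivative of 10 (5-OH free) | COc1c(O[Si](C(C)C)(C(C)C)C(C)C)cc([C@@H]2CC(=O)c3c(O)c(CC=C(C)C)c(O[Si](C(C)C)(C(C)C)C(C)C)c(CC=C(C)C)c3O2)cc1B1OC(C)(C)C(C)(C)O1 | intermediate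
14 | prenyl bromide, 1-bromo-3-methylbut-2-ene | CC(C)=CCBr | starting material
15 | 7,3'-bis-O-(triisopropylsilyl)isoamoritin | COc1c(O[Si](C(C)C)(C(C)C)C(C)C)cc([C@@H]2CC(=O)c3c(O)c(CC=C(C)C)c(O[Si](C(C)C)(C(C)C)C(C)C)c(CC=C(C)C)c3O2)cc1CC=C(C)C | intermediate
16 | isoamoritin, (2S)-5,7-dihydroxy-2-[3-hydroxy-4-methoxy-5-(3-methylbut-2-enyl)phenyl]-6,8-bis(3-methylbut-2-enyl)chroman-4-one | COc1c(O)cc([C@@H]2CC(=O)c3c(O)c(CC=C(C)C)c(O)c(CC=C(C)C)c3O2)cc1CC=C(C)C | target

**Step count and risks**

Total steps: 6. Longest linear sequence: 6 steps (1 to 16).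

Steps most likely to fail:

1. Step 2 (twofold quinone methide alkenylation). The quinone methide may escape the boronate and oligomerise or alkylate a second flavanone, or the second arm may ionise only sluggishly once the first prenyl group is in place. The fallback puts the ring A prenyl groups in by halogenation and cross-coupling, which is known chemistry. It sets out from 1: NIS (2.1 equiv, DMF, 0 °C) should iodinate the two activated ring A positions to give (2S)-6,8-diiodohesperetin F1. A Migita–Kosugi–Stille coupling of F1 with tributyl(3-methylbut-2-enyl)stannane (Pd(PPh3)4, DMF, 80 °C, no base) should then replace both iodides by linear prenyl groups. It comes back to the route at 9.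

2. Step 4 (C–H borylation). C–H activation at ring B is slow because each open position has one ortho neighbour, so iridium boryl and hydride species may consume the prenyl alkenes instead, and some boryl group may enter at C6'. The fallback functionalises ring B first, on the alkene-free flavanone, where forcing conditions and isomer separation cost little; the quinone methide step then ends the synthesis. It sets out from 1: silylation as in step 3 gives 7,3'-bis-O-(triisopropylsilyl)hesperetin F2, whose ring A C–H bonds each lie between two oxygens and should stay untouched. The borylation protocol of step 4 passes through the 5-O-boryl ester F3 and the 5-O-boryl 5'-boronate F4 (both in the flask) to the 5'-boronate F5. Coupling with 14 as in step 5 gives the 5'-prenyl bis-silyl ether F6, and desilylation as in step 6 gives (2S)-5'-prenylhesperetin F7. The Mannich reaction of step 1 gives its 6,8-bis[(dimethylamino)methyl] derivative F8. The alkenylation of step 2 with 5 then runs through the C8 quinone methide F9, the 8-prenyl mono-Mannich base F10 and the C6 quinone methide F11 (all in the flask), and comes back to the route at 16.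

3. Step 5 (allyl–aryl coupling). The aqueous base may strip the 7-O-silyl group (followed by O-prenylation) or erode C2 through enolisation and ring opening, and reductive elimination may occur in part at the tertiary allyl terminus, giving the reverse-prenyl isomer. The fallback is a base-free dehydrative coupling of the free boronic acid with a tertiary allylic alcohol. It sets out from 13: NaIO4 and NH4OAc in acetone/water at rt cleave the pinacol ester to the 5'-boronic acid F12. Zerovalent palladium (Pd(PPh3)4, THF, 60 °C, no base) then couples F12 with 2-methylbut-3-en-2-ol, whose hydroxyl is activated by the boronic acid itself, at the CH2 terminus of the η3-prenyl complex. It comes back to the route at 15.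

**Further compounds**

F1 | step 2 | (2S)-6,8-diiodohesperetin | COc1ccc([C@@H]2CC(=O)c3c(O)c(I)c(O)c(I)c3O2)cc1O
F2 | step 4 | 7,3'-bis-O-(triisopropylsilyl)hesperetin | COc1ccc([C@@H]2CC(=O)c3c(O)cc(O[Si](C(C)C)(C(C)C)C(C)C)cc3O2)cc1O[Si](C(C)C)(C(C)C)C(C)C
F3 | step 4 | 5-O-(pinacolatoboryl) ester of F2 | COc1ccc([C@@H]2CC(=O)c3c(OB4OC(C)(C)C(C)(C)O4)cc(O[Si](C(C)C)(C(C)C)C(C)C)cc3O2)cc1O[Si](C(C)C)(C(C)C)C(C)C
F4 | step 4 | 5-O-(pinacolatoboryl)-5'-(pinacolatoboryl) derivative of F2 | COc1c(O[Si](C(C)C)(C(C)C)C(C)C)cc([C@@H]2CC(=O)c3c(OB4OC(C)(C)C(C)(C)O4)cc(O[Si](C(C)C)(C(C)C)C(C)C)cc3O2)cc1B1OC(C)(C)C(C)(C)O1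
F5 | step 4 | 5'-(pinacolatoboryl) derivative of F2 | COc1c(O[Si](C(C)C)(C(C)C)C(C)C)cc([C@@H]2CC(=O)c3c(O)cc(O[Si](C(C)C)(C(C)C)C(C)C)cc3O2)cc1B1OC(C)(C)C(C)(C)O1
F6 | step 4 | 5'-prenyl-7,3'-bis-O-(triisopropylsilyl)hesperetin | COc1c(O[Si](C(C)C)(C(C)C)C(C)C)cc([C@@H]2CC(=O)c3c(O)cc(O[Si](C(C)C)(C(C)C)C(C)C)cc3O2)cc1CC=C(C)C
F7 | step 4 | (2S)-5'-prenylhesperetin | COc1c(O)cc([C@@H]2CC(=O)c3c(O)cc(O)cc3O2)cc1CC=C(C)C
F8 | step 4 | (2S)-6,8-bis[(dimethylamino)methyl]-5'-prenylhesperetin | COc1c(O)cc([C@@H]2CC(=O)c3c(O)c(CN(C)C)c(O)c(CN(C)C)c3O2)cc1CC=C(C)C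
F9 | step 4 | C8 quinone methide of F8 (7-oxo-8-methylidene form) | COc1c(O)cc([C@@H]2CC(=O)C3=C(O2)C(=C)C(=O)C(CN(C)C)=C3O)cc1CC=C(C)C
F10 | step 4 | (2S)-6-[(dimethylamino)methyl]-8,5'-diprenylhesperetin | COc1c(O)cc([C@@H]2CC(=O)c3c(O)c(CN(C)C)c(O)c(CC=C(C)C)c3O2)cc1CC=C(C)C
F11 | step 4 | C6 quinone methide of F10 (7-oxo-6-methylidene form) | COc1c(O)cc([C@@H]2CC(=O)C3=C(O)C(=C)C(=O)C(CC=C(C)C)=C3O2)cc1CC=C(C)C
F12 | step 5 | 5'-boronic acid corresponding to 13 | COc1c(O[Si](C(C)C)(C(C)C)C(C)C)cc([C@@H]2CC(=O)c3c(O)c(CC=C(C)C)c(O[Si](C(C)C)(C(C)C)C(C)C)c(CC=C(C)C)c3O2)cc1B(O)O
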